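The route rests on cutting ring B across C7–C8 and C9–C10. Ring B of the target holds the all-carbon quaternary centre C10 directly beside the fully substituted C8=C9 double bond, with an oxygen on C6; a [4+2] cycloaddition between a ring A 2-silyloxy diene (C10=C5–C6(OSi)=C7) and a but-2-ynoyl dienophile (C17–C8≡C9–C11) delivers that whole array at once. One chiral copper-catalysed operation thus closes ring B, sets C10, leaves C6 as a masked ketone and C11 as an activated acyl group. The precursors are the TBS enol ether of the ring A methyl ketone and an N-ynoyl pyrazole. C5, C7 and C6 follow by substrate control; the side chain is joined at C11 by sulfone alkylation.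

Key step: step 5

Numbering: labdane locants are used (ring A C1–C5/C10, ring B C5–C10, C11 on C9, C17 on C8, C18/C19 on C4, C20 on C10); C15 bicycles are named as 12,13,14,15,16-pentanorlabdanes; β is the face of the C20 methyl group, α the opposite face.

The enantiomer of the tert-butyl bis(oxazoline) ligand that gives the (10S) adduct 8 is used in step 5.

Step 1
Reactants: 1 β-cyclocitral
Product: 2 1-(2,6,6-trimethylcyclohex-1-en-1-yl)ethanol (racemic)
Conditions: MeMgBr, Et2O, 0 °C; then aq. NH4Cl
Reagents that add atoms: methylmagnesium bromide, C[Mg]Br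
Why: Grignard 1,2-addition to the aldehyde should be clean because the β carbon of the enal is fully substituted, and the racemic carbinol centre is removed in step 2.

Step 2
Reactants: 2 1-(2,6,6-trimethylcyclohex-1-en-1-yl)ethanol
Product: 3 1-(2,6,6-trimethylcyclohex-1-en-1-yl)ethanone
Conditions: IBX, EtOAc, 80 °C
Reagents that add atoms: none
Why: Hypervalent-iodine oxidation of a secondary allylic alcohol to the ketone under neutral conditions should leave the tetrasubstituted alkene untouched.

Step 3
Reactants: 3 1-(2,6,6-trimethylcyclohex-1-en-1-yl)ethanone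
Product: 4 tert-butyldimethylsilyl enol ether of ketone 3 (2-silyloxy diene)
Conditions: LiN(iPr)2, THF, −78 °C; then t-BuMe2SiCl, DMPU, −78 °C → rt
Reagents that add atoms: tert-butyldimethylsilyl chloride, CC(C)(C)[Si](C)(C)Cl
Why: Kinetic deprotonation of the acetyl methyl group (the only α hydrogens) followed by O-silylation (silyl enol ether formation) should give the cross-conjugated diene, the TBS group being chosen to survive the Lewis acid of step 5 and the basic and hydridic steps 6–11.

Step 4
Reactants: 5 but-2-ynoic acid; 6 3,5-dimethyl-1H-pyrazole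
Product: 7 1-(3,5-dimethylpyrazol-1-yl)but-2-yn-1-one
Conditions: DCC, CH2Cl2, 0 °C → rt
Reagents that add atoms: none
Why: Carbodiimide-mediated N-acylation of the pyrazole (amide-type coupling) should give one product because the two nitrogen atoms of 6 are equivalent by tautomerism.

Step 5
Reactants: 4 tert-butyldimethylsilyl enol ether diene; 7 1-(3,5-dimethylpyrazol-1-yl)but-2-yn-1-one
Product: 8 1-[(10S)-6-(tert-butyldimethylsilyloxy)-12,13,14,15,16-pentanorlabda-5,8-dien-11-oyl]-3,5-dimethylpyrazole
Conditions: Cu(OTf)2 (10 mol %), t-Bu-bis(oxazoline) (11 mol %, one enantiomer), molecular sieves 4 Å, CH2Cl2, −40 → 0 °C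
Reagents that add atoms: none
Why: Proposed new method: the acyl pyrazole should chelate the divalent copper centre of Cu(OTf)2·ligand through its carbonyl oxygen and pyrazole N2, which lowers the alkyne LUMO, and diene 4 should add in a concerted but asynchronous [4+2] in which the enol ether terminus C7 bonds to the β-alkyne carbon C8 ahead of C10–C9. The closest known reaction types are divalent-copper bis(oxazoline)-catalysed Diels–Alder reactions of chelating N-acyl dienophiles, N-alkynoyl pyrazoles included, and thermal cycloadditions of 1-vinyl-2,6,6-trimethylcyclohexene with acetylenic esters; their combination on a diene with a fully substituted terminus under asymmetric catalysis has not been shown. Ring B closes as a six-membered carbocycle by intermolecular [4+2] cycloaddition, both σ bonds forming on one face of the diene. The only new stereocentre, C10, is controlled by the ligand: its tert-butyl groups block one face of the chelated ynoyl plane and push the ring A bulk of the diene to one side, so that C9 meets a single enantiotopic face of C10. The step needs regioselectivity (C7 to C8, C10 to C9), which the C6 silyloxy group secures by making C7 the nucleophilic terminus while the acyl group makes C8 the electrophilic carbon, and it needs the enol ether to survive, for which the TBS group and the sieves are chosen. The 1,4-diene product cannot aromatise because C10 is quaternary.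

Step 6
Reactants: 8 bicyclic acyl pyrazole
Product: 9 6-(tert-butyldimethylsilyloxy)-12,13,14,15,16-pentanorlabda-5,8-dien-11-ol
Conditions: LiBH4, THF, MeOH (2 equiv), 0 °C → rt
Reagents that add atoms: none
Why: Borohydride reduction of the N-acyl pyrazole (an activated amide) to the primary allylic alcohol should be 1,2-selective because C8 is fully substituted, and the TBS enol ether is inert to hydride and keeps C6 masked.

Step 7
Reactants: 9 bicyclic allylic alcohol
Product: 11 11-(phenylsulfonyl)-6-(tert-butyldimethylsilyloxy)-12,13,14,15,16-pentanorlabda-5,8-diene, via allylic chloride 10 (not isolated)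
Conditions: MeSO2Cl, LiCl, 2,4,6-collidine, DMF, 0 °C; then PhSO2Na, rt
Reagents that add atoms: sodium benzenesulfinate, [Na+].[O-]S(=O)c1ccccc1
Why: Mesylation with in situ chloride exchange should give the primary allylic chloride without acid, and SN2 S-alkylation of the sulfinate (allylic sulfone synthesis by nucleophilic substitution) then places the sulfone on C11 in a buffered aprotic medium that spares the enol ether.

Step 8
Reactants: 12 prenyl acetate
Product: 13 (E)-4-hydroxy-3-methylbut-2-en-1-yl acetate
Conditions: SeO2 (cat.), t-BuOOH, CH2Cl2, rt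
Reagents that add atoms: tert-butyl hydroperoxide, CC(C)(C)OO
Why: SeO2-catalysed allylic oxidation (ene reaction then [2,3]-sigmatropic shift) should oxidise the methyl group trans to the acetoxymethyl substituent and so fix the E geometry of the later C13=C14 bond; 12 thereby supplies C12–C16.

Step 9
Reactants: 13 (E)-4-hydroxy-3-methylbut-2-en-1-yl acetate
Product: 14 (E)-4-bromo-3-methylbut-2-en-1-yl acetate
Conditions: CBr4, PPh3, CH2Cl2, 0 °C
Reagents that add atoms: carbon tetrabromide, BrC(Br)(Br)Br
Why: The Appel reaction should convert the primary allylic alcohol into the bromide by SN2 displacement without allylic transposition or loss of the E geometry.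

Step 10
Reactants: 11 bicyclic allylic sulfone; 14 (E)-4-bromo-3-methylbut-2-en-1-yl acetate
Product: 15 11-(phenylsulfonyl)-6-(tert-butyldimethylsilyloxy)labda-5,8,13E-trien-15-yl acetate (C11 epimers)
Conditions: n-BuLi, THF, −78 °C; then 14, −78 → −40 °C
Reagents that add atoms: none
Why: The α-sulfonyl carbanion should be alkylated at C11 by the primary allylic bromide (sulfone alkylation) faster than it attacks the acetate at low temperature, forming C11–C12 with the E alkene intact, and the C11 epimers converge in step 11.

Step 11
Reactants: 15 alkylated sulfone acetate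
Product: 17 6-(tert-butyldimethylsilyloxy)labda-5,8,13E-trien-15-ol, via hydroxy sulfone 16 (not isolated)
Conditions: LiBHEt3 (5 equiv), THF, 0 °C; then PdCl2(dppp) (5 mol %), 0 °C → rt
Reagents that add atoms: none
Why: LiBHEt3 should first cleave the acetate (ester reduction) so that no allylic carboxylate remains, then zerovalent palladium formed from PdCl2(dppp) ionises the allylic sulfone to a π-allyl complex that takes hydride at the less substituted C11 terminus (palladium-catalysed reductive desulfonylation), which keeps the C8=C9 and E C13=C14 double bonds in place.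

Step 12
Reactants: 17 desulfonylated silyl enol ether alcohol
Product: 18 15-hydroxylabda-8,13E-dien-6-one (5α-H)
Conditions: 1 M HCl, THF, 0 °C → rt
Reagents that add atoms: none
Why: Acid hydrolysis of the silyl enol ether should protonate C5 on the α face, away from the C20 and axial C4 methyl groups, to give the trans-fused ketone, which is also the thermodynamically preferred ring fusion, while short cold exposure avoids drift of C8=C9 into conjugation.

Step 13
Reactants: 18 15-hydroxylabda-8,13E-dien-6-one
Product: 20 7α,15-bis(triethylsilyloxy)labda-8,13E-dien-6-one, via dihydroxy ketone 19 (not isolated)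
Conditions: KN(SiMe3)2 (2.2 equiv), THF, −78 °C; trans-2-(phenylsulfonyl)-3-phenyloxaziridine, −78 °C; then Et3SiCl, −78 → 0 °C
Reagents that add atoms: trans-2-(phenylsulfonyl)-3-phenyloxaziridine, O=S(=O)(c1ccccc1)N1OC1c1ccccc1; chlorotriethylsilane, CC[Si](Cl)(CC)CC
Why: Deprotonation at the doubly activated C7 (α to the ketone and allylic) should give the kinetic dienolate, whose hydroxylation by the N-sulfonyloxaziridine (enolate α-hydroxylation) occurs on the α face opposite the C20 methyl group to set 7α-O, and both potassium alkoxides are silylated in the same flask so that the base-sensitive α-ketol is never handled.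

Step 14
Reactants: 20 7α,15-bis(triethylsilyloxy)labda-8,13E-dien-6-one
Product: 21 7α,15-bis(triethylsilyloxy)labda-8,13E-dien-6β-ol
Conditions: NaBH4, EtOH/THF, 0 °C
Reagents that add atoms: none
Why: Borohydride reduction of the ketone should take place from the α face because the β face of C6 is screened by the syn-axial C4 and C10 methyl groups, giving the axial 6β-alcohol, and the trans-diaxial relation to the 7α-silyloxy group rules out silyl migration.

Step 15
Reactants: 21 7α,15-bis(triethylsilyloxy)labda-8,13E-dien-6β-ol; 22 isovaleryl chloride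
Product: 23 6β-(3-methylbutanoyloxy)-7α,15-bis(triethylsilyloxy)labda-8,13E-diene
Conditions: DMAP, pyridine, 50 °C
Reagents that add atoms: none
Why: DMAP-catalysed acylation (nucleophilic acyl transfer) should esterify the only free hydroxyl group, excess acid chloride and gentle heating being used because the axial 6β-OH is hindered.

Step 16
Reactants: 23 bis(triethylsilyl) ether ester
Product: 24 6β-(3-methylbutanoyloxy)labda-8,13E-diene-7α,15-diol (target, 5S,6S,7S,10S)
Conditions: HF·pyridine, pyridine, THF, 0 °C → rt
Reagents that add atoms: none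
Why: Buffered fluoride desilylation should remove both triethylsilyl ethers without touching the ester, and the trans-diaxial 6β-ester/7α-hydroxyl arrangement cannot reach the cyclic orthoester needed for acyl migration.

Compound list
1 | β-cyclocitral (2,6,6-trimethylcyclohex-1-ene-1-carbaldehyde) | CC1=C(C=O)C(C)(C)CCC1 | starting material
2 | 1-(2,6,6-trimethylcyclohex-1-en-1-yl)ethanol, racemic | CC(O)C1=C(C)CCCC1(C)C | intermediate
3 | 1-(2,6,6-trimethylcyclohex-1-en-1-yl)ethanone | CC(=O)C1=C(C)CCCC1(C)C | intermediate
4 | tert-butyldimethylsilyl enol ether of 3 (diene C10=C5–C6(OTBS)=C7) | C=C(O[Si](C)(C)C(C)(C)C)C1=C(C)CCCC1(C)C | intermediate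
5 | but-2-ynoic acid | CC#CC(=O)O | starting material
6 | 3,5-dimethyl-1H-pyrazole | Cc1cc(C)n[nH]1 | starting material
7 | 1-(3,5-dimethylpyrazol-1-yl)but-2-yn-1-one | CC#CC(=O)n1nc(C)cc1C | intermediate
8 | (10S)-6-TBSO-pentanorlabda-5,8-dien-11-oyl 3,5-dimethylpyrazole: C5=C6(OTBS), C8=C9, acyl pyrazole on C9, C20 methyl β | CC1=C(C(=O)n3nc(C)cc3C)[C@@]2(C)CCCC(C)(C)C2=C(O[Si](C)(C)C(C)(C)C)C1 | intermediate
9 | 6-TBSO-pentanorlabda-5,8-dien-11-ol (C10 as in 8) | CC1=C(CO)[C@@]2(C)CCCC(C)(C)C2=C(O[Si](C)(C)C(C)(C)C)C1 | intermediate
10 | 11-chloro-6-TBSO-pentanorlabda-5,8-diene (not isolated) | CC1=C(CCl)[C@@]2(C)CCCC(C)(C)C2=C(O[Si](C)(C)C(C)(C)C)C1 | intermediate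
11 | 11-(phenylsulfonyl)-6-TBSO-pentanorlabda-5,8-diene | CC1=C(CS(=O)(=O)c3ccccc3)[C@@]2(C)CCCC(C)(C)C2=C(O[Si](C)(C)C(C)(C)C)C1 | intermediate
12 | prenyl acetate (3-methylbut-2-en-1-yl acetate) | CC(C)=CCOC(C)=O | starting material
13 | (E)-4-hydroxy-3-methylbut-2-en-1-yl acetate | OC/C(C)=C/COC(C)=O | intermediate
14 | (E)-4-bromo-3-methylbut-2-en-1-yl acetate | BrC/C(C)=C/COC(C)=O | intermediate
15 | 11-(phenylsulfonyl)-6-TBSO-labda-5,8,13E-trien-15-yl acetate, C11 epimers | CC1=C(C(C/C(C)=C/COC(C)=O)S(=O)(=O)c3ccccc3)[C@@]2(C)CCCC(C)(C)C2=C(O[Si](C)(C)C(C)(C)C)C1 | intermediate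
16 | 11-(phenylsulfonyl)-6-TBSO-labda-5,8,13E-trien-15-ol, C11 epimers (not isolated) | CC1=C(C(C/C(C)=C/CO)S(=O)(=O)c3ccccc3)[C@@]2(C)CCCC(C)(C)C2=C(O[Si](C)(C)C(C)(C)C)C1 | intermediate
17 | 6-TBSO-labda-5,8,13E-trien-15-ol | CC1=C(CC/C(C)=C/CO)[C@@]2(C)CCCC(C)(C)C2=C(O[Si](C)(C)C(C)(C)C)C1 | intermediate
18 | 15-hydroxylabda-8,13E-dien-6-one (5α-H, 10β-methyl; 5S,10S) | CC1=C(CC/C(C)=C/CO)[C@@]2(C)CCCC(C)(C)[C@@H]2C(=O)C1 | intermediate
19 | 7α,15-dihydroxylabda-8,13E-dien-6-one (not isolated) | CC1=C(CC/C(C)=C/CO)[C@@]2(C)CCCC(C)(C)[C@@H]2C(=O)[C@H]1O | intermediate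
20 | 7α,15-bis(triethylsilyloxy)labda-8,13E-dien-6-one | CC1=C(CC/C(C)=C/CO[Si](CC)(CC)CC)[C@@]2(C)CCCC(C)(C)[C@@H]2C(=O)[C@H]1O[Si](CC)(CC)CC | intermediate
21 | 7α,15-bis(triethylsilyloxy)labda-8,13E-dien-6β-ol | CC1=C(CC/C(C)=C/CO[Si](CC)(CC)CC)[C@@]2(C)CCCC(C)(C)[C@@H]2[C@H](O)[C@H]1O[Si](CC)(CC)CC | intermediate
22 | isovaleryl chloride (3-methylbutanoyl chloride) | CC(C)CC(Cl)=O | starting material
23 | 6β-(3-methylbutanoyloxy)-7α,15-bis(triethylsilyloxy)labda-8,13E-diene | CC1=C(CC/C(C)=C/CO[Si](CC)(CC)CC)[C@@]2(C)CCCC(C)(C)[C@@H]2[C@H](OC(=O)CC(C)C)[C@H]1O[Si](CC)(CC)CC | intermediate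
24 | 6β-(3-methylbutanoyloxy)labda-8,13E-diene-7α,15-diol (5S,6S,7S,10S) | CC1=C(CC/C(C)=C/CO)[C@@]2(C)CCCC(C)(C)[C@@H]2[C@H](OC(=O)CC(C)C)[C@H]1O | target

Total step count: 16.
Longest linear sequence: 13 steps (1 → 2 → 3 → 4 → 8 → 9 → 11 → 15 → 17 → 18 → 20 → 21 → 23 → 24, steps 1, 2, 3, 5, 6, 7, 10–16).

Steps most likely to fail

Step 5. The Lewis acid may strip or transfer the silyl group of the diene, the addition may stop after the first C7–C8 bond without ring closure at the crowded C10 terminus, or the catalyst may discriminate poorly between the two faces at C10. Fallback with known chemistry, setting out from acid 5 and diene 4: acid 5 is activated as its pivalic mixed anhydride (t-BuCOCl, Et3N, THF) and treated with the lithium salt of (S)-4-benzyloxazolidin-2-one to give (S)-4-benzyl-3-(but-2-ynoyl)oxazolidin-2-one F1. Heating F1 with 4 (toluene, 110 °C, sealed tube) is the uncatalysed [4+2] known for 1-vinyl-2,6,6-trimethylcyclohexenes and acetylenic acyl dienophiles; it should give two C10 diastereomers, from which the (10S) imide adduct F2 is separated by chromatography or crystallisation. LiBH4 (THF, MeOH, 0 °C) then removes the auxiliary reductively, and the route is rejoined at alcohol 9.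

Step 13. The dialkoxide of the α-ketol may tautomerise through the enediol to the conjugated 6-hydroxy-7-ketone or be oxidised further before it is silylated, the enolate may add to the sulfonimine by-product, or attack on C7 may not be fully α-selective. Fallback, setting out from 18: Et3SiOTf (excess) and Et3N (CH2Cl2, −78 → 0 °C) silylate O15 and convert the ketone into the conjugated dienol ether 6,15-bis(triethylsilyloxy)labda-6,8,13E-triene F3. Rubottom oxidation with dimethyldioxirane (acetone/CH2Cl2, −78 °C) epoxidises the electron-rich C6=C7 bond on the α face, and the silyloxy epoxide rearranges by 1,4-silyl shift on warming. The route is rejoined at the 7α-silyloxy ketone 20.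

Step 11. Oxidative addition of zerovalent palladium into the hindered C11–S bond may be slow, so that hydride delivery competes poorly with β-hydride elimination or with transposition of the C8=C9 double bond; the carbanion alkylation of step 10 that feeds it may also be slowed by crowding at C11. Fallback without a sulfone, setting out from alcohol 9: chloride 10 is made as in step 7 but isolated and used to alkylate the sodium enolate of allyl acetoacetate (NaH, THF, NaI cat.), giving allyl 2-acetyl-3-(bicyclic)propanoate F4. Pd(OAc)2/PPh3 with HCO2H–Et3N (THF, rt) removes the allyl ester with decarboxylation to give 6-TBSO-14,15-dinorlabda-5,8-dien-13-one F5. Horner–Wadsworth–Emmons olefination with triethyl phosphonoacetate (NaH, THF) gives, after removal of the minor Z isomer, ethyl 6-TBSO-labda-5,8,13E-trien-15-oate F6. i-Bu2AlH (CH2Cl2, −78 °C) reduces the ester, and the route is rejoined at allylic alcohol 17.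

Further compounds
F1 | step 5 | (S)-4-benzyl-3-(but-2-ynoyl)oxazolidin-2-one | CC#CC(=O)N1[C@@H](Cc2ccccc2)COC1=O
F2 | step 5 | (10S) imide adduct: analogue of 8 carrying (S)-4-benzyloxazolidin-2-one in place of the pyrazole | CC1=C(C(=O)N3[C@@H](Cc4ccccc4)COC3=O)[C@@]2(C)CCCC(C)(C)C2=C(O[Si](C)(C)C(C)(C)C)C1
F3 | step 13 | 6,15-bis(triethylsilyloxy)labda-6,8,13E-triene (5α-H) | CC1=C(CC/C(C)=C/CO[Si](CC)(CC)CC)[C@@]2(C)CCCC(C)(C)[C@@H]2C(O[Si](CC)(CC)CC)=C1
F4 | step 11 | allyl 2-acetyl-3-[6-TBSO-pentanorlabda-5,8-dien-11-yl... C11 unit]propanoate (C12 epimers) | CC1=C(CC(C(C)=O)C(=O)OCC=C)[C@@]2(C)CCCC(C)(C)C2=C(O[Si](C)(C)C(C)(C)C)C1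
F5 | step 11 | 6-TBSO-14,15-dinorlabda-5,8-dien-13-one | CC1=C(CCC(C)=O)[C@@]2(C)CCCC(C)(C)C2=C(O[Si](C)(C)C(C)(C)C)C1
F6 | step 11 | ethyl 6-TBSO-labda-5,8,13E-trien-15-oate | CC1=C(CC/C(C)=C/C(=O)OCC)[C@@]2(C)CCCC(C)(C)C2=C(O[Si](C)(C)C(C)(C)C)C1
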